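**Retrosynthetic overview**
1. The target comes from a trans-aldol adduct carried as its benzylic acetate, with both phenols as benzyl ethers. One final hydrogenolysis removes all three groups.
2. The key disconnection is C3–C(benzylic) of the vanillyl arm. It is an intermolecular aldol addition of the lithium enolate of (R)-4-(3-benzyloxy-4-methoxybenzyl)butyrolactone to O-benzylvanillin, in which C4 directs C3 to trans.
3. The butyrolactone is the only ring built, and it is closed before the aldol step. It forms by lactonisation of a γ-hydroxy tert-butyl ester, which comes from borane reduction of an (R)-2-(arylmethyl)succinic acid 4-tert-butyl ester.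
4. C4 is set by Evans alkylation of the 3-arylpropanoyl imide of (S)-4-benzyloxazolidin-2-one with tert-butyl bromoacetate.
5. The 3-arylpropanoic acid comes from isovanillin and malonic acid (Knoevenagel–Doebner, hydrogenation, benzylation). O-Benzylvanillin comes from vanillin.

Assumption: the carbinol carbon made in step 11 is carried as both epimers (drawn without configuration) because it becomes a CH2 group in step 13; LiN(SiMe3)2, NaN(SiMe3)2 and BH3·THF are used as bought solutions.

**Route**

Step 1
Reactants: 1 isovanillin (3-hydroxy-4-methoxybenzaldehyde); 2 malonic acid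
Product: 4 (E)-3-(3-hydroxy-4-methoxyphenyl)prop-2-enoic acid (isoferulic acid), via arylidenemalonic acid 3 (not isolated)
Conditions: 2 (2 equiv), piperidine (0.1 equiv), pyridine, 90 °C, 4 h; then cold aq. HCl, filter
Reagents that add atoms: none
Why: In this Knoevenagel–Doebner condensation the amine-catalysed aldol-type condensation with a non-enolisable aldehyde is followed by decarboxylation in hot pyridine, which gives only the (E)-acid, and the meta-hydroxyl cannot trigger a second decarboxylation.

Step 2
Reactants: 4 isoferulic acid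
Product: 5 3-(3-hydroxy-4-methoxyphenyl)propanoic acid
Conditions: H2 (1 atm), 10% Pd/C, EtOAc/EtOH, rt
Reagents that add atoms: none
Why: Catalytic hydrogenation of the conjugated C=C bond is fast and clean, and doing it before any benzyl ether is present removes all chemoselectivity questions.

Step 3
Reactants: 5 3-(3-hydroxy-4-methoxyphenyl)propanoic acid
Product: 6 benzyl 3-[3-(benzyloxy)-4-methoxyphenyl]propanoate
Conditions: BnBr (2.3 equiv), K2CO3 (3 equiv), DMF, 60 °C
Reagents that add atoms: benzyl bromide, BrCc1ccccc1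
Why: Williamson ether synthesis and carboxylate O-alkylation (both SN2 on a benzylic bromide) are driven to exhaustive benzylation, so no mixture of partly alkylated material results.

Step 4
Reactants: 6 benzyl 3-[3-(benzyloxy)-4-methoxyphenyl]propanoate
Product: 7 3-[3-(benzyloxy)-4-methoxyphenyl]propanoic acid
Conditions: 2 M NaOH, THF/MeOH, 40 °C; wash basic phase with MTBE; then 1 M HCl
Reagents that add atoms: sodium hydroxide, [Na+].[OH-]
Why: Saponification (BAC2 ester hydrolysis) cleaves only the benzyl ester because the aryl benzyl ether is inert to hydroxide.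

Step 5
Reactants: 7 3-[3-(benzyloxy)-4-methoxyphenyl]propanoic acid; 8 (4S)-4-benzyl-1,3-oxazolidin-2-one
Product: 10 (4S)-4-benzyl-3-{3-[3-(benzyloxy)-4-methoxyphenyl]propanoyl}-1,3-oxazolidin-2-one, via mixed pivalic anhydride 9 (not isolated)
Conditions: PivCl, Et3N (2.5 equiv), THF, −20 °C, 1 h; then LiCl (1.1 equiv), 8, −20 °C to rt
Reagents that add atoms: none
Why: In this N-acylation of the Evans auxiliary by the mixed-anhydride method, the hindered pivaloyl carbonyl steers attack to the wanted acyl group, LiCl/Et3N activates the oxazolidinone without strong base, and the auxiliary stereocentre is untouched.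

Step 6
Reactants: 10 the N-acyl oxazolidinone; 11 tert-butyl bromoacetate
Product: 13 tert-butyl (3R)-3-{[3-(benzyloxy)-4-methoxyphenyl]methyl}-4-[(4S)-4-benzyl-2-oxo-1,3-oxazolidin-3-yl]-4-oxobutanoate, via sodium Z-enolate 12 (not isolated)
Conditions: NaN(SiMe3)2 (1.1 equiv), THF, −78 °C, 45 min; then 11 (1.8 equiv), −78 to −30 °C; aq. NH4Cl; chromatography or crystallisation to one diastereomer
Reagents that add atoms: none
Why: In this Evans asymmetric alkylation the chelated Z-enolate is attacked by the reactive α-bromo ester on the face away from the benzyl group of the (S)-auxiliary, which sets the (R) centre (the future lactone C4) with dr typically at least 95:5.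

Step 7
Reactants: 13 the alkylated imide
Product: 15 (2R)-2-{[3-(benzyloxy)-4-methoxyphenyl]methyl}-4-tert-butoxy-4-oxobutanoic acid, via peroxy acid 14 (not isolated)
Conditions: LiOH·H2O (2 equiv), 30% H2O2 (4 equiv), THF/H2O 3:1, 0 °C; then aq. Na2SO3; extract auxiliary with CH2Cl2; then cold 1 M HCl to pH 3
Reagents that add atoms: hydrogen peroxide, OO
Why: In this hydroperoxide cleavage of the Evans imide the α-effect nucleophile attacks the exocyclic carbonyl selectively at 0 °C without epimerising the α-centre or touching the tert-butyl ester, and sulfite then reduces the peroxy acid to the acid.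

Step 8
Reactants: 15 the (R)-succinic half-ester
Product: 16 tert-butyl (3R)-4-[3-(benzyloxy)-4-methoxyphenyl]-3-(hydroxymethyl)butanoate
Conditions: BH3·THF (1.5 equiv), THF, 0 °C to rt; then MeOH, evaporate
Reagents that add atoms: none
Why: This chemoselective borane reduction works because BH3 reduces a free carboxylic acid far faster than a tert-butyl ester and affects neither the stereocentre nor the benzyl ether.

Step 9
Reactants: 16 the γ-hydroxy tert-butyl ester
Product: 17 (4R)-4-{[3-(benzyloxy)-4-methoxyphenyl]methyl}oxolan-2-one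
Conditions: p-TsOH·H2O (10 mol %), toluene, 80 °C
Reagents that add atoms: none
Why: Acid-catalysed lactonisation (intramolecular transesterification, 5-exo-trig) is driven by five-membered ring formation and loss of tert-butanol, and it keeps the (R) configuration because the stereocentre takes no part.

Step 10
Reactants: 18 vanillin (4-hydroxy-3-methoxybenzaldehyde)
Product: 19 4-(benzyloxy)-3-methoxybenzaldehyde
Conditions: BnBr (1.1 equiv), K2CO3 (1.5 equiv), DMF, 50 °C
Reagents that add atoms: benzyl bromide, BrCc1ccccc1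
Why: Williamson ether synthesis of an acidic phenol with a benzylic bromide is essentially quantitative and leaves the aldehyde untouched.

Step 11
Reactants: 17 the (R)-lactone; 19 4-(benzyloxy)-3-methoxybenzaldehyde
Product: 21 (3S,4R)-4-{[3-(benzyloxy)-4-methoxyphenyl]methyl}-3-{[4-(benzyloxy)-3-methoxyphenyl](hydroxy)methyl}oxolan-2-one (3,4-trans; both carbinol epimers), via lithium enolate 20 (not isolated)
Conditions: LiN(SiMe3)2 (1.05 equiv), THF, −78 °C, 45 min; then 19 (1.2 equiv), −78 °C, 2 h; AcOH quench at −78 °C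
Reagents that add atoms: none
Why: In this intermolecular aldol addition of a lactone lithium enolate to a non-enolisable aldehyde, the aldehyde approaches anti to the C4 arylmethyl group and so sets C3 trans to C4 (3S by CIP, the spatial arrangement of the target), while the cold acid quench blocks retro-aldol.

Step 12
Reactants: 21 the aldol adduct
Product: 22 [4-(benzyloxy)-3-methoxyphenyl][(3S,4R)-4-{[3-(benzyloxy)-4-methoxyphenyl]methyl}-2-oxooxolan-3-yl]methyl acetate (both epimers at the acetate carbon)
Conditions: Ac2O (3 equiv), pyridine, DMAP (5 mol %), CH2Cl2, 0 °C to rt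
Reagents that add atoms: acetic anhydride, CC(=O)OC(C)=O
Why: DMAP-catalysed O-acetylation turns the hydroxyl into a benzylic acetate that can be hydrogenolysed under neutral conditions, and pyridine is too weak a base to cause E1cB elimination or C3 epimerisation at this temperature.

Step 13
Reactants: 22 the benzylic acetate
Product: 23 (3R,4R)-3-[(4-hydroxy-3-methoxyphenyl)methyl]-4-[(3-hydroxy-4-methoxyphenyl)methyl]oxolan-2-one
Conditions: H2 (3 bar), 10% Pd/C, EtOAc, rt, 16 h
Reagents that add atoms: none
Why: Catalytic hydrogenolysis cleaves both aryl benzyl ethers and the electron-rich benzylic C–OAc bond in one neutral operation that avoids acid-promoted Friedel–Crafts closure to an aryltetralin, and C3 and C4 are untouched (C3 reads R only because the CIP priorities change).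

**Compound list**
1 | isovanillin (3-hydroxy-4-methoxybenzaldehyde) | COc1ccc(C=O)cc1O | starting material
2 | malonic acid | OC(=O)CC(=O)O | starting material
3 | 2-[(3-hydroxy-4-methoxyphenyl)methylidene]propanedioic acid | COc1ccc(C=C(C(=O)O)C(=O)O)cc1O | intermediate
4 | (E)-3-(3-hydroxy-4-methoxyphenyl)prop-2-enoic acid | COc1ccc(/C=C/C(=O)O)cc1O | intermediate
5 | 3-(3-hydroxy-4-methoxyphenyl)propanoic acid | COc1ccc(CCC(=O)O)cc1O | intermediate
6 | benzyl 3-[3-(benzyloxy)-4-methoxyphenyl]propanoate | COc1ccc(CCC(=O)OCc2ccccc2)cc1OCc1ccccc1 | intermediate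
7 | 3-[3-(benzyloxy)-4-methoxyphenyl]propanoic acid | COc1ccc(CCC(=O)O)cc1OCc1ccccc1 | intermediate
8 | (4S)-4-benzyl-1,3-oxazolidin-2-one | O=C1OC[C@H](Cc2ccccc2)N1 | starting material
9 | 3-[3-(benzyloxy)-4-methoxyphenyl]propanoic pivalic anhydride | COc1ccc(CCC(=O)OC(=O)C(C)(C)C)cc1OCc1ccccc1 | intermediate
10 | (4S)-4-benzyl-3-{3-[3-(benzyloxy)-4-methoxyphenyl]propanoyl}-1,3-oxazolidin-2-one | COc1ccc(CCC(=O)N2C(=O)OC[C@@H]2Cc2ccccc2)cc1OCc1ccccc1 | intermediate
11 | tert-butyl bromoacetate | CC(C)(C)OC(=O)CBr | starting material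
12 | sodium (Z)-enolate of 10 | COc1ccc(C/C=C(\[O-])N2C(=O)OC[C@@H]2Cc2ccccc2)cc1OCc1ccccc1.[Na+] | intermediate
13 | tert-butyl (3R)-3-{[3-(benzyloxy)-4-methoxyphenyl]methyl}-4-[(4S)-4-benzyl-2-oxo-1,3-oxazolidin-3-yl]-4-oxobutanoate | COc1ccc(C[C@H](CC(=O)OC(C)(C)C)C(=O)N2C(=O)OC[C@@H]2Cc2ccccc2)cc1OCc1ccccc1 | intermediate
14 | (2R)-2-{[3-(benzyloxy)-4-methoxyphenyl]methyl}-4-tert-butoxy-4-oxobutaneperoxoic acid | COc1ccc(C[C@H](CC(=O)OC(C)(C)C)C(=O)OO)cc1OCc1ccccc1 | intermediate
15 | (2R)-2-{[3-(benzyloxy)-4-methoxyphenyl]methyl}-4-tert-butoxy-4-oxobutanoic acid | COc1ccc(C[C@H](CC(=O)OC(C)(C)C)C(=O)O)cc1OCc1ccccc1 | intermediate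
16 | tert-butyl (3R)-4-[3-(benzyloxy)-4-methoxyphenyl]-3-(hydroxymethyl)butanoate | COc1ccc(C[C@H](CC(=O)OC(C)(C)C)CO)cc1OCc1ccccc1 | intermediate
17 | (4R)-4-{[3-(benzyloxy)-4-methoxyphenyl]methyl}oxolan-2-one | COc1ccc(C[C@H]2COC(=O)C2)cc1OCc1ccccc1 | intermediate
18 | vanillin (4-hydroxy-3-methoxybenzaldehyde) | COc1cc(C=O)ccc1O | starting material
19 | 4-(benzyloxy)-3-methoxybenzaldehyde | COc1cc(C=O)ccc1OCc1ccccc1 | intermediate
20 | lithium enolate of 17 (C4 unchanged) | COc1ccc(C[C@H]2COC([O-])=C2)cc1OCc1ccccc1.[Li+] | intermediate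
21 | (3S,4R)-4-{[3-(benzyloxy)-4-methoxyphenyl]methyl}-3-{[4-(benzyloxy)-3-methoxyphenyl](hydroxy)methyl}oxolan-2-one, both carbinol epimers | COc1ccc(C[C@H]2COC(=O)[C@@H]2C(O)c2ccc(OCc3ccccc3)c(OC)c2)cc1OCc1ccccc1 | intermediate
22 | [4-(benzyloxy)-3-methoxyphenyl][(3S,4R)-4-{[3-(benzyloxy)-4-methoxyphenyl]methyl}-2-oxooxolan-3-yl]methyl acetate, both epimers | COc1ccc(C[C@H]2COC(=O)[C@@H]2C(OC(C)=O)c2ccc(OCc3ccccc3)c(OC)c2)cc1OCc1ccccc1 | intermediate
23 | (3R,4R)-3-[(4-hydroxy-3-methoxyphenyl)methyl]-4-[(3-hydroxy-4-methoxyphenyl)methyl]oxolan-2-one | COc1ccc(C[C@H]2COC(=O)[C@@H]2Cc2ccc(O)c(OC)c2)cc1O | target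

**Totals**
Total step count: 13.
Longest linear sequence: 12 (steps 1–9 and 11–13). Step 10 is the only side-branch step.

**Steps most likely to fail**

**Step 11 (aldol addition).**
- Risk: the addition is reversible. Retro-aldol on warming or proton transfer from unreacted lactone can limit conversion.
- Fallback: it sets out from 19 together with enolate 20 of lactone 17, and it comes back at 21.
- Aldehyde 19 is oxidised with iodine and KOH in MeOH at 0 °C to methyl 4-(benzyloxy)-3-methoxybenzoate F1.
- Enolate 20, made with 2.2 equiv of LiN(SiMe3)2, is acylated by this non-enolisable ester in a crossed Claisen condensation (THF, −78 °C to rt). The acidity of the β-keto lactone product makes this irreversible.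
- Acidic work-up gives the thermodynamic trans isomer (3S,4R)-3-[4-(benzyloxy)-3-methoxybenzoyl]-4-{[3-(benzyloxy)-4-methoxyphenyl]methyl}oxolan-2-one F2.
- NaBH4 in MeOH/THF at −20 °C reduces only the ketone and gives 21 as an epimer mixture.

**Step 13 (hydrogenolysis of the benzylic acetate).**
- Risk: the hindered secondary C–OAc bond may cleave slowly. Alternatively, after O-debenzylation, loss of acetic acid toward a quinone methide or benzylidene lactone could erode the C3 configuration.
- Fallback: it sets out from 22 and comes back at 23.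
- DBU in CH2Cl2 at rt eliminates acetic acid on purpose (E1cB) to give (3E,4R)-4-{[3-(benzyloxy)-4-methoxyphenyl]methyl}-3-{[4-(benzyloxy)-3-methoxyphenyl]methylidene}oxolan-2-one F3.
- H2 with 10% Pd/C in EtOAc/EtOH saturates the alkene from the face away from the C4 substituent and removes both benzyl ethers. The main product is the cis lactone (3S,4R)-3-[(4-hydroxy-3-methoxyphenyl)methyl]-4-[(3-hydroxy-4-methoxyphenyl)methyl]oxolan-2-one F4.
- NaOMe (4 equiv) in MeOH at 50 °C, then 1 M HCl, equilibrates C3 through the enolate to the more stable trans lactone 23. C4 is not acidic and is not touched.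

**Step 6 (Evans alkylation with the bromoacetate).**
- Risk: the electrophile has acidic α-protons and can quench the enolate, which gives incomplete conversion or a lower dr.
- Fallback: it sets out from 10 through the same enolate 12, and it comes back at 17.
- Enolate 12 is alkylated with allyl iodide, which has no acidic protons and attacks the same face. The product is (4S)-4-benzyl-3-[(2S)-2-{[3-(benzyloxy)-4-methoxyphenyl]methyl}pent-4-enoyl]-1,3-oxazolidin-2-one F5, whose descriptor differs only through CIP priority.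
- LiBH4 with MeOH (1 equiv) in Et2O at 0 °C removes the auxiliary reductively and gives (2S)-2-{[3-(benzyloxy)-4-methoxyphenyl]methyl}pent-4-en-1-ol F6.
- Lemieux–Johnson cleavage (OsO4 cat., NaIO4, 2,6-lutidine, dioxane/H2O) gives, after spontaneous ring closure, (4R)-4-{[3-(benzyloxy)-4-methoxyphenyl]methyl}oxolan-2-ol F7 as an anomer mixture.
- TEMPO/PhI(OAc)2 in CH2Cl2 oxidises this lactol to lactone 17.

**Further compounds**
F1 | step 11 | methyl 4-(benzyloxy)-3-methoxybenzoate | COC(=O)c1ccc(OCc2ccccc2)c(OC)c1
F2 | step 11 | (3S,4R)-3-[4-(benzyloxy)-3-methoxybenzoyl]-4-{[3-(benzyloxy)-4-methoxyphenyl]methyl}oxolan-2-one | COc1ccc(C[C@H]2COC(=O)[C@@H]2C(=O)c2ccc(OCc3ccccc3)c(OC)c2)cc1OCc1ccccc1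
F3 | step 13 | (3E,4R)-4-{[3-(benzyloxy)-4-methoxyphenyl]methyl}-3-{[4-(benzyloxy)-3-methoxyphenyl]methylidene}oxolan-2-one | COc1ccc(C[C@H]2COC(=O)/C2=C/c2ccc(OCc3ccccc3)c(OC)c2)cc1OCc1ccccc1
F4 | step 13 | (3S,4R)-3-[(4-hydroxy-3-methoxyphenyl)methyl]-4-[(3-hydroxy-4-methoxyphenyl)methyl]oxolan-2-one (cis) | COc1ccc(C[C@H]2COC(=O)[C@H]2Cc2ccc(O)c(OC)c2)cc1O
F5 | step 6 | (4S)-4-benzyl-3-[(2S)-2-{[3-(benzyloxy)-4-methoxyphenyl]methyl}pent-4-enoyl]-1,3-oxazolidin-2-one | COc1ccc(C[C@H](CC=C)C(=O)N2C(=O)OC[C@@H]2Cc2ccccc2)cc1OCc1ccccc1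
F6 | step 6 | (2S)-2-{[3-(benzyloxy)-4-methoxyphenyl]methyl}pent-4-en-1-ol | COc1ccc(C[C@H](CC=C)CO)cc1OCc1ccccc1
F7 | step 6 | (4R)-4-{[3-(benzyloxy)-4-methoxyphenyl]methyl}oxolan-2-ol (anomer mixture) | COc1ccc(C[C@H]2COC(O)C2)cc1OCc1ccccc1
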